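**Retrosynthetic overview**

- Target 9 comes from 8 by hydrogenolysis of the C6–O benzyl ether, and 8 from 7 by fluoride removal of a SiMe3 group on C2.
- The strategy rests on ring C: C4 is a carbonyl carbon ortho to the O1 oxygen on ring A (a salicylaldehyde), and C2–C3 is a two-carbon unit with ring B on C3 and only hydrogen on C2 (an aryl alkyne whose other terminus carries a removable silyl group).
- Key disconnection: ring C of 7 is cut at C3–C4 and O1–C2, giving salicylaldehyde 3 and aryl silyl alkyne 6.
- 3 comes from phenol 1 by ortho-formylation; 6 comes from aryl iodide 4 and trimethylsilylacetylene 5 by Sonogashira coupling.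
- Ring order: rings A and B are bought; ring C is the only ring formed (step 3).

Key step: step 3

Assumption: phenol 1 is taken as a catalogue compound, and chromone numbering (O1, C2, C3, C4, C4a, C5–C8, C8a; ring A benzo, ring B the 3-aryl group, ring C the pyranone) is used throughout.

**Route**

Step 1
Reactants: 1 4-(benzyloxy)-3-methoxyphenol
Product: 3 5-(benzyloxy)-2-hydroxy-4-methoxybenzaldehyde, via salicyl alcohol 2 (not isolated)
Conditions: MgCl2 (1.5 equiv), Et3N (3.75 equiv), (CH2O)n (7 equiv), MeCN, reflux; then 1 M HCl
Reagents that add atoms: paraformaldehyde (as formaldehyde), C=O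
Why: Magnesium-mediated ortho-formylation (Casnati–Skattebøl), in which the magnesium phenoxide delivers formaldehyde to the ortho carbon and the salicyl alkoxide 2 is oxidised by a second formaldehyde through an Oppenauer-type hydride transfer; the ortho position para to OMe should react, since the one flanked by OH and OMe is blocked.

Step 2
Reactants: 4 5-iodo-1,2,3-trimethoxybenzene; 5 trimethylsilylacetylene
Product: 6 trimethyl[(3,4,5-trimethoxyphenyl)ethynyl]silane
Conditions: PdCl2(PPh3)2 (2 mol %), CuI (4 mol %), Et3N/THF, rt to 50 °C
Reagents that add atoms: none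
Why: Sonogashira coupling (oxidative addition of the aryl iodide to zerovalent palladium, transmetalation from the copper acetylide, reductive elimination), in which the C(sp)–Si bond should stay intact because neither fluoride nor alkoxide is present.

Step 3
Reactants: 3 5-(benzyloxy)-2-hydroxy-4-methoxybenzaldehyde; 6 trimethyl[(3,4,5-trimethoxyphenyl)ethynyl]silane (1.5 equiv)
Product: 7 6-(benzyloxy)-7-methoxy-3-(3,4,5-trimethoxyphenyl)-2-(trimethylsilyl)-4H-chromen-4-one
Conditions: [Cp*Rh(MeCN)3](SbF6)2 (5 mol %), anhydrous Cu(OAc)2 (2.2 equiv), 1,2-dichloroethane, 80 °C, N2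
Reagents that add atoms: none
Why: Proposed new method: the phenoxide of 3 binds the cationic Cp*Rh fragment of trivalent rhodium and acetate-assisted cleavage of the formyl C–H bond gives a five-membered acyl rhodacycle; alkyne 6 then inserts into the Rh–acyl bond so that the acyl carbon bonds to the aryl-bearing alkyne carbon (C3–C4) and rhodium to the silyl-bearing carbon, C–O reductive elimination from the seven-membered oxa-rhodacycle forms O1–C2, and Cu(OAc)2 returns monovalent rhodium to the trivalent state. The closest known reaction is the rhodium-catalysed oxidative annulation of salicylaldehydes with diaryl and dialkyl alkynes to 2,3-disubstituted chromones; the use of an aryl silyl alkyne in this aldehyde C–H manifold is the untested part. Ring C closes as a six-membered ring in a formal [4+2] oxidative annulation, O1–C8a–C4a–C4 coming from 3 and C2–C3 from 6, the closing event being the C–O reductive elimination. No stereocenter is formed. The step needs one insertion orientation (silicon at C2, ring B at C3), which should be secured because the long Rh–C bond accommodates the bulky SiMe3 group better than the short forming C–C bond, silicon stabilises a carbon–metal bond alpha to it, and the beta-silicon effect, reinforced by the electron-rich trimethoxyphenyl ring, makes the aryl-bearing carbon the acceptor for the migrating acyl group, the same bias that places silicon next to the heteroatom in Larock heteroannulations. A preformed silver-free catalyst and anhydrous Cu(OAc)2 are chosen so that the C(sp)–Si bond of 6 is not cleaved before insertion.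

Step 4
Reactants: 7 6-(benzyloxy)-7-methoxy-3-(3,4,5-trimethoxyphenyl)-2-(trimethylsilyl)-4H-chromen-4-one
Product: 8 6-(benzyloxy)-7-methoxy-3-(3,4,5-trimethoxyphenyl)-4H-chromen-4-one
Conditions: Bu4NF (1.2 equiv), AcOH (1.2 equiv), THF, 0 °C to rt
Reagents that add atoms: none
Why: Fluoride-induced protodesilylation of an alkenyl silane, in which fluoride attacks silicon and the C2 carbanion (an sp2 anion alpha to the ring oxygen of an electron-poor pyranone) is protonated by the acetic acid buffer, which should also keep hydroxide from opening ring C.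

Step 5
Reactants: 8 6-(benzyloxy)-7-methoxy-3-(3,4,5-trimethoxyphenyl)-4H-chromen-4-one
Product: 9 6-hydroxy-7-methoxy-3-(3,4,5-trimethoxyphenyl)-4H-chromen-4-one (target)
Conditions: H2 (1 atm), 10% Pd/C, EtOAc/MeOH, rt, stopped after one equivalent of H2
Reagents that add atoms: none
Why: Hydrogenolysis of a benzyl aryl ether, which should be faster than saturation of the C2=C3 bond because that bond is a trisubstituted vinylogous ester alkene.

**Compound list**

1 | 4-(benzyloxy)-3-methoxyphenol | COc1cc(O)ccc1OCc1ccccc1 | starting material
2 | 4-(benzyloxy)-2-(hydroxymethyl)-5-methoxyphenol (salicyl alcohol, formed as its magnesium salt) | COc1cc(O)c(CO)cc1OCc1ccccc1 | intermediate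
3 | 5-(benzyloxy)-2-hydroxy-4-methoxybenzaldehyde | COc1cc(O)c(C=O)cc1OCc1ccccc1 | intermediate
4 | 5-iodo-1,2,3-trimethoxybenzene | COc1cc(I)cc(OC)c1OC | starting material
5 | trimethylsilylacetylene | C#C[Si](C)(C)C | starting material
6 | trimethyl[(3,4,5-trimethoxyphenyl)ethynyl]silane | COc1cc(C#C[Si](C)(C)C)cc(OC)c1OC | intermediate
7 | 6-(benzyloxy)-7-methoxy-3-(3,4,5-trimethoxyphenyl)-2-(trimethylsilyl)-4H-chromen-4-one | COc1cc2oc([Si](C)(C)C)c(-c3cc(OC)c(OC)c(OC)c3)c(=O)c2cc1OCc1ccccc1 | intermediate
8 | 6-(benzyloxy)-7-methoxy-3-(3,4,5-trimethoxyphenyl)-4H-chromen-4-one | COc1cc2occ(-c3cc(OC)c(OC)c(OC)c3)c(=O)c2cc1OCc1ccccc1 | intermediate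
9 | 6-hydroxy-7-methoxy-3-(3,4,5-trimethoxyphenyl)-4H-chromen-4-one | COc1cc2occ(-c3cc(OC)c(OC)c(OC)c3)c(=O)c2cc1O | target

**Step count and risks**

Total step count: 5. Longest linear sequence: 4 steps (step 1 or step 2, then steps 3, 4 and 5).

Steps most likely to fail:

Step 3 (proposed new method). The insertion may take the opposite orientation and leave silicon on C3. Acetate may cleave the C(sp)–Si bond of 6 before insertion, after which copper would dimerise the alkyne. The acyl rhodacycle may also extrude CO. Loss of silicon from 7 after ring closure would be harmless, since it leads to 8. The fallback uses known chemistry, sets out from 3 and comes back to the route at 8, so that step 4 is bypassed. MeMgBr (2.5 equiv, THF, 0 °C) adds to the aldehyde to give racemic 4-(benzyloxy)-2-(1-hydroxyethyl)-5-methoxyphenol F1. MnO2 (CH2Cl2, rt) oxidises the benzylic alcohol to 1-[5-(benzyloxy)-2-hydroxy-4-methoxyphenyl]ethan-1-one F2. DMF dimethyl acetal (toluene, 90 °C) converts the methyl ketone into (E)-1-[5-(benzyloxy)-2-hydroxy-4-methoxyphenyl]-3-(dimethylamino)prop-2-en-1-one F3. Iodine (CHCl3, rt) closes ring C with iodination at C3 to give 6-(benzyloxy)-3-iodo-7-methoxy-4H-chromen-4-one F4. Suzuki–Miyaura coupling of this iodide with purchased (3,4,5-trimethoxyphenyl)boronic acid (Pd(dppf)Cl2, Na2CO3, DME/H2O, 80 °C) attaches ring B at C3 and should give 8.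

Step 4. Fluoride or adventitious hydroxide may add to C2 and open ring C instead of attacking silicon, or C–Si cleavage may be too slow under buffered conditions. The fallback sets out from 7, comes back at 8, and makes the ring opening the method. Aqueous KOH in EtOH at reflux degrades ring C (hydroxide addition at C2, ring opening, retro-Claisen loss of C2 together with its silyl group) to the deoxybenzoin 1-[5-(benzyloxy)-2-hydroxy-4-methoxyphenyl]-2-(3,4,5-trimethoxyphenyl)ethan-1-one F5. DMF dimethyl acetal (toluene, 80–100 °C) then supplies C2 again: the enaminone 1-[5-(benzyloxy)-2-hydroxy-4-methoxyphenyl]-3-(dimethylamino)-2-(3,4,5-trimethoxyphenyl)prop-2-en-1-one F6 forms and should cyclise in the flask, with loss of dimethylamine, to 8. Both operations are classical isoflavone chemistry.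

Step 5. Saturation of the C2=C3 bond may compete with cleavage of the benzyl C–O bond, and longer exposure may reduce the ring further. The fallback sets out from 7, comes back at 9, and exchanges the order of the last two operations. Hydrogenolysis (H2, 10% Pd/C, EtOAc, rt) is run on 7, whose C2=C3 bond is tetrasubstituted and shielded by SiMe3 and should therefore resist reduction. This should give 6-hydroxy-7-methoxy-3-(3,4,5-trimethoxyphenyl)-2-(trimethylsilyl)-4H-chromen-4-one F7. Buffered Bu4NF/AcOH (THF, rt) then removes silicon to give 9.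

Further compounds
F1 | step 3 | 4-(benzyloxy)-2-(1-hydroxyethyl)-5-methoxyphenol (racemic) | COc1cc(O)c(C(C)O)cc1OCc1ccccc1
F2 | step 3 | 1-[5-(benzyloxy)-2-hydroxy-4-methoxyphenyl]ethan-1-one | COc1cc(O)c(C(C)=O)cc1OCc1ccccc1
F3 | step 3 | (E)-1-[5-(benzyloxy)-2-hydroxy-4-methoxyphenyl]-3-(dimethylamino)prop-2-en-1-one | COc1cc(O)c(C(=O)/C=C/N(C)C)cc1OCc1ccccc1
F4 | step 3 | 6-(benzyloxy)-3-iodo-7-methoxy-4H-chromen-4-one | COc1cc2occ(I)c(=O)c2cc1OCc1ccccc1
F5 | step 4 | 1-[5-(benzyloxy)-2-hydroxy-4-methoxyphenyl]-2-(3,4,5-trimethoxyphenyl)ethan-1-one | COc1cc(O)c(C(=O)Cc2cc(OC)c(OC)c(OC)c2)cc1OCc1ccccc1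
F6 | step 4 | 1-[5-(benzyloxy)-2-hydroxy-4-methoxyphenyl]-3-(dimethylamino)-2-(3,4,5-trimethoxyphenyl)prop-2-en-1-one (alkene geometry not defined) | COc1cc(O)c(C(=O)C(=CN(C)C)c2cc(OC)c(OC)c(OC)c2)cc1OCc1ccccc1
F7 | step 5 | 6-hydroxy-7-methoxy-3-(3,4,5-trimethoxyphenyl)-2-(trimethylsilyl)-4H-chromen-4-one | COc1cc2oc([Si](C)(C)C)c(-c3cc(OC)c(OC)c(OC)c3)c(=O)c2cc1O
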